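## Retrosynthetic overview
1. A retro intramolecular Diels–Alder (IMDA) disconnection at C3a–C7a and C6–C7 opens the target to the acyclic (2E,4Z,7E,9E,11E,13E)-hexaenoic acid 16. Its only stereocentre is C3. Both rings form together in the last step.
2. Acid 16 is cut at the C1–C7a sp2–sp2 bond. This bond is made by a Ni-electrocatalytic reductive alkenyl–alkenyl coupling of a Z-alkenyl iodide with (E)-3-iodo-2-methylacrylic acid.
3. The Z-alkenyl iodide (C1=C2) comes from Stork–Zhao iodo-olefination of an α-methyl tetraenal.
4. The tetraene (C4–C5 and C4–Me) comes from stepwise double Negishi substitution of a Roche-ester-derived 1,1-dibromoalkene. The trienyl partner is built from benzalacetone by iterative Zr-catalysed carboalumination.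
5. C3 is bought in the Roche ester. C3a, C6, C7 and C7a are all relayed from it in the cycloaddition.

Numbering used: C1(Et)=C2–C3(Me)–C3a–C4(Me)=C5–C6(Me, dienyl)–C7(Me, CO2H)–C7a. The side chain is C1'H=C2'(Me)–C3'H=C4'H–Ph.

Assumption: compound 15 and all reagents are catalogue items (15 is otherwise two steps from diethyl methylmalonate and iodoform).

## Route

**Step 1**
Reactants: 1, methyl (R)-3-hydroxy-2-methylpropanoate ((R)-Roche ester)
Product: 2, methyl (R)-3-[(tert-butyldimethylsilyl)oxy]-2-methylpropanoate
Conditions: TBSCl, imidazole, CH2Cl2, 0→23 °C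
Reagents that add atoms: tert-butyldimethylsilyl chloride, CC(C)(C)[Si](C)(C)Cl
Why: Standard silyl ether protection of the primary alcohol leaves the purchased stereocentre (future C3) untouched.

**Step 2**
Reactants: 2
Product: 3, (R)-3-[(tert-butyldimethylsilyl)oxy]-2-methylpropanal
Conditions: DIBAL-H (1.05 equiv), CH2Cl2, –78 °C; Rochelle salt
Reagents that add atoms: none
Why: In this partial ester reduction the aluminium hemiacetal survives at –78 °C, so the aldehyde is released only on work-up and does not epimerise.

**Step 3**
Reactants: 3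
Product: 4, (S)-tert-butyl[(4,4-dibromo-2-methylbut-3-en-1-yl)oxy]dimethylsilane
Conditions: CBr4, PPh3, 2,6-lutidine, CH2Cl2, 0 °C
Reagents that add atoms: carbon tetrabromide, BrC(Br)(Br)Br
Why: Corey–Fuchs (Ramirez) dibromo-olefination is essentially non-basic, so the α-stereocentre is retained (the descriptor changes by CIP priority only), and the new carbon becomes C4.

**Step 4**
Reactants: 5, (E)-4-phenylbut-3-en-2-one (benzalacetone)
Product: 6, (E)-but-1-en-3-yn-1-ylbenzene
Conditions: LDA, THF, –78 °C; ClP(O)(OEt)2, –78→23 °C; LDA (2.3 equiv), –78→23 °C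
Reagents that add atoms: none
Why: This is a methyl ketone to terminal alkyne conversion through the kinetic enol phosphate and base-induced elimination, and the styryl E-alkene is not involved.

**Step 5**
Reactants: 6
Product: 7, [(1E,3E)-4-iodo-3-methylbuta-1,3-dien-1-yl]benzene
Conditions: Me3Al, Cp2ZrCl2 (25 mol %), CH2Cl2, 23 °C; then I2, THF, –30 °C
Reagents that add atoms: trimethylaluminium, C[Al](C)C; iodine, II
Why: Zr-catalysed syn-carboalumination (Negishi) places Me on the internal alkyne carbon, and iodinolysis with retention fixes the E C1'=C2' alkene.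

**Step 6**
Reactants: 7
Product: 8, [(1E,3E)-3-methylhexa-1,3-dien-5-yn-1-yl]benzene
Conditions: HC≡CMgBr, ZnBr2, THF; Pd(PPh3)4 (3 mol %), 23 °C
Reagents that add atoms: ethynylmagnesium bromide, C#C[Mg]Br
Why: Negishi alkynylation of an alkenyl iodide proceeds with retention, and ethynylzinc gives the free terminal alkyne (C5≡C6) directly.

**Step 7**
Reactants: 8 (1.2 equiv); 4
Product: 9, tert-butyl{[(2S,3Z,5E,7E,9E)-4-bromo-2,6,8-trimethyl-10-phenyldeca-3,5,7,9-tetraen-1-yl]oxy}dimethylsilane
Conditions: 8, Me3Al, Cp2ZrCl2, CH2Cl2, 23 °C; evaporate; ZnBr2, 4, PdCl2(DPEphos) (5 mol %), THF, 23 °C, dark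
Reagents that add atoms: trimethylaluminium, C[Al](C)C
Why: A second syn-carboalumination sets E C5=C6, and in the trans-selective Negishi monoalkenylation Pd inserts only into the less hindered C–Br bond trans to the alkyl group, so C5 ends up trans to C3.

**Step 8**
Reactants: 9
Product: 10, tert-butyldimethyl{[(2S,3E,5E,7E,9E)-2,4,6,8-tetramethyl-10-phenyldeca-3,5,7,9-tetraen-1-yl]oxy}silane
Conditions: Me2Zn, Pd(PtBu3)2 (5 mol %), THF, 23 °C, dark
Reagents that add atoms: dimethylzinc, C[Zn]C
Why: Negishi methylation of the 2-bromo-1,3-diene with the bulky PtBu3 catalyst goes with retention, which is why 9 is isolated free of the first catalyst, and it gives E C3a=C4.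

**Step 9**
Reactants: 10
Product: 11, (2S,3E,5E,7E,9E)-2,4,6,8-tetramethyl-10-phenyldeca-3,5,7,9-tetraen-1-ol
Conditions: TBAF, THF, 0 °C
Reagents that add atoms: none
Why: Fluoride desilylation does not affect the polyene or the stereocentre.

**Step 10**
Reactants: 11
Product: 12, (2S,3E,5E,7E,9E)-2,4,6,8-tetramethyl-10-phenyldeca-3,5,7,9-tetraenal
Conditions: Dess–Martin periodinane, NaHCO3, CH2Cl2, 0 °C; used crude, no silica
Reagents that add atoms: none
Why: Buffered Dess–Martin oxidation is neutral and fast, which minimises enolisation or conjugation of the α-chiral β,γ-unsaturated aldehyde.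

**Step 11**
Reactants: 12; 13, propyltriphenylphosphonium bromide
Product: 14, [(1E,3E,5E,7E,9S,10Z)-11-iodo-3,5,7,9-tetramethyltrideca-1,3,5,7,10-pentaen-1-yl]benzene
Conditions: 13, n-BuLi, THF; I2, –78 °C; NaHMDS, –20 °C; then 12, –78 °C, dark
Reagents that add atoms: iodine, II (13 supplies C1 and the ethyl group)
Why: In the Stork–Zhao olefination the non-stabilised α-iodo ylide adds under kinetic control to give the alkene with I cis to the aldehyde residue (Z, so C3 will be cis to C7a), and fast addition at –78 °C outruns enolisation of C3.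

**Step 12**
Reactants: 14; 15, (E)-3-iodo-2-methylacrylic acid (2.5 equiv)
Product: 16, (2E,4Z,6S,7E,9E,11E,13E)-4-ethyl-2,6,8,10,12-pentamethyl-14-phenyltetradeca-2,4,7,9,11,13-hexaenoic acid
Conditions: 15 is silylated in situ with BSA (DMA, 23 °C, 30 min) and added by syringe pump (6 h) to 14, NiBr2·glyme (15 mol %), dtbbpy (18 mol %), NaI (0.2 M), DMA. Undivided cell, Zn(+)|Ni foam(–), –1.3 V vs Ag/AgCl (about 3.5 F/mol), 10 °C, dark, Ar. Cold aq. citric acid work-up cleaves the TMS ester. Extract with Et2O containing BHT and use crude; any 17 already formed is carried along.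
Reagents that add atoms: none beyond reactant 15, OC(=O)/C(C)=C/I (the TMS group from BSA is lost on work-up and leaves no atoms)
Why: Proposed new method: cathodically generated (dtbbpy)Ni(0) inserts into an alkenyl C–I bond, the alkenyl–Ni(II) iodide is reduced at the cathode to alkenyl–Ni(I), and this activates a second alkenyl iodide and reductively eliminates the C1–C7a diene bond with retention at both alkenes; whichever iodide enters first, cross-selectivity follows because two α-branched alkenyl groups from 14 on one Ni centre are sterically disfavoured and acrylate–acrylate coupling is starved by slow addition of the excess, more reactive partner; transient silylation removes the acidic proton that would otherwise cause hydrogen evolution and protodeiodination, and the potential is about 0.8 V short of polyene reduction, with no excited state that could scramble the tetraene; the closest known reaction types are Ni-catalysed and Ni/Pd-catalysed reductive cross-electrophile coupling of alkenyl halides and triflates with metal reductants, and Ni-electrocatalytic alkenyl halide homocoupling and alkenyl–alkyl coupling.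

**Step 13**
Reactants: 16
Product: 17, zyggomphic acid B. The ring fusion is trans, with C3a-H α and C7a-H β. C3-Me, C6-Me and C7-Me are α. The C6 dienyl group and C7 CO2H are β.
Conditions: toluene (5 mM), BHT (10 mol %), 80 °C, 16 h, dark, Ar
Reagents that add atoms: none
Why: In this thermal type-1 intramolecular Diels–Alder reaction the Z C1=C2 alkene holds the E-dienophile (C7=C7a) next to the E,E-diene (C3a=C4–C5=C6), the purchased C3 centre selects the diene face (C3–H eclipses the C4 methyl, A1,3 strain, so C3-Me ends trans to C4), the carboxyl-endo transition state gives the trans fusion (C3a, C7a), and the diene and dienophile geometries transfer suprafacially to the vicinal quaternary centres C6 and C7.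

## Compound list
| No. | Name | SMILES | Role |
|---|---|---|---|
| 1 | methyl (R)-3-hydroxy-2-methylpropanoate | OC[C@@H](C)C(=O)OC | starting material |
| 2 | methyl (R)-3-(TBSO)-2-methylpropanoate | CC(C)(C)[Si](C)(C)OC[C@@H](C)C(=O)OC | intermediate |
| 3 | (R)-3-(TBSO)-2-methylpropanal | CC(C)(C)[Si](C)(C)OC[C@@H](C)C=O | intermediate |
| 4 | (S)-tert-butyl[(4,4-dibromo-2-methylbut-3-en-1-yl)oxy]dimethylsilane | CC(C)(C)[Si](C)(C)OC[C@@H](C)C=C(Br)Br | intermediate |
| 5 | (E)-4-phenylbut-3-en-2-one | CC(=O)/C=C/c1ccccc1 | starting material |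
| 6 | (E)-but-1-en-3-yn-1-ylbenzene | C#C/C=C/c1ccccc1 | intermediate |
| 7 | [(1E,3E)-4-iodo-3-methylbuta-1,3-dien-1-yl]benzene | I/C=C(C)/C=C/c1ccccc1 | intermediate |
| 8 | [(1E,3E)-3-methylhexa-1,3-dien-5-yn-1-yl]benzene | C#C/C=C(C)/C=C/c1ccccc1 | intermediate |
| 9 | (2S,3Z,5E,7E,9E)-4-bromo-tetraene TBS ether | CC(C)(C)[Si](C)(C)OC[C@@H](C)/C=C(Br)/C=C(C)/C=C(C)/C=C/c1ccccc1 | intermediate |
| 10 | (2S,3E,5E,7E,9E)-2,4,6,8-tetramethyl-10-phenyldecatetraenyl TBS ether | CC(C)(C)[Si](C)(C)OC[C@@H](C)/C=C(C)/C=C(C)/C=C(C)/C=C/c1ccccc1 | intermediate |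
| 11 | (2S,3E,5E,7E,9E)-2,4,6,8-tetramethyl-10-phenyldeca-3,5,7,9-tetraen-1-ol | OC[C@@H](C)/C=C(C)/C=C(C)/C=C(C)/C=C/c1ccccc1 | intermediate |
| 12 | (2S,3E,5E,7E,9E)-2,4,6,8-tetramethyl-10-phenyldeca-3,5,7,9-tetraenal | O=C[C@@H](C)/C=C(C)/C=C(C)/C=C(C)/C=C/c1ccccc1 | intermediate |
| 13 | propyltriphenylphosphonium bromide | CCC[P+](c1ccccc1)(c1ccccc1)c1ccccc1.[Br-] | starting material |
| 14 | [(1E,3E,5E,7E,9S,10Z)-11-iodo-3,5,7,9-tetramethyltrideca-1,3,5,7,10-pentaen-1-yl]benzene | CC/C(I)=C/[C@@H](C)/C=C(C)/C=C(C)/C=C(C)/C=C/c1ccccc1 | intermediate |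
| 15 | (E)-3-iodo-2-methylacrylic acid | OC(=O)/C(C)=C/I | starting material |
| 16 | (2E,4Z,6S,7E,9E,11E,13E)-4-ethyl-2,6,8,10,12-pentamethyl-14-phenyltetradeca-2,4,7,9,11,13-hexaenoic acid | OC(=O)/C(C)=C/C(CC)=C\[C@@H](C)/C=C(C)/C=C(C)/C=C(C)/C=C/c1ccccc1 | intermediate |
| 17 | zyggomphic acid B, (1R,3aR,4R,5S,7aS)-3-ethyl-1,4,5,7-tetramethyl-5-[(1E,3E)-2-methyl-4-phenylbuta-1,3-dien-1-yl]-3a,4,5,7a-tetrahydro-1H-indene-4-carboxylic acid | CCC1=C[C@@H](C)[C@@H]2C(C)=C[C@](C)(/C=C(C)/C=C/c3ccccc3)[C@](C)(C(=O)O)[C@@H]12 | target |

## Step count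
- Total steps: 13.
- Longest linear sequence: 10 (steps 1–3 then 7–13, or equally steps 4–6 then 7–13).

## Steps most likely to fail
1. **Step 12 (new electroreductive alkenyl–alkenyl coupling).**
   - Risks: acrylate homocoupling may outrun the cross-coupling. Compound 14 may undergo protodeiodination or Z→E erosion at alkenyl–Ni.
   - Fallback (known chemistry): Stille coupling of 14 with 2-(trimethylsilyl)ethyl (E)-2-methyl-3-(tributylstannyl)acrylate (Pd2dba3, AsPh3, CuTC). Fluoride cleavage of the TMSE ester then gives 16, or it can be done after the cycloaddition.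
2. **Step 13 (IMDA forming two vicinal quaternary centres).**
   - Risks: the inside methyl on C6 disfavours the s-cis diene and slows the reaction. A 1,5-H shift from C3 across the Z-dienoate, exo cyclisation or attack on the wrong diene face may then compete.
   - Fallback: change the dienophile instead of forcing the acid.
     - Join 14 to (E)-3-iodo-2-methylprop-2-enal in place of 15.
     - Cyclise the more electrophilic hexaenal with a Lewis acid (Me2AlCl, CH2Cl2, –40 °C), where endo selectivity is higher and sigmatropic shifts are frozen out.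
     - Finish with a Pinnick oxidation (NaClO2, 2-methyl-2-butene).
3. **Step 11 (Stork–Zhao olefination on aldehyde 12 from step 10).**
   - Risks: the doubly activated C3–H can epimerise or conjugate into the polyene, and yields of trisubstituted Z-iodides are modest.
   - Fallback: reverse the order of chain growth.
     - Start from (S)-Roche ester and install the Z-iodoalkene first on the robust silyloxy aldehyde.
     - Desilylate and oxidise.
     - Grow the tetraene with Pd-free olefinations that tolerate the alkenyl iodide (Ph3P=C(Me)CHO three times, then diethyl benzylphosphonate).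
     - This converges on the same 14.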